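**Plan** (chromenone numbering: O1, C2 with the heptadecyl chain, C3, C4 with OH, C4a, C5=O, C6–C8, C8a; ring A = carbocycle, ring B = dihydropyran)
- Retrosynthesis: first the C4–O ether to a removable chiral group, then C2–C3 and C4–C4a together (formal [4+2]), then the C2 leaving group and the O1–C2 bond, back to cyclohexane-1,3-dione and octadecanal.
- Enabling feature: O1 is both the enol-ether oxygen of the vinylogous ester (C8a=C4a–C5=O of ring A) and the acetal-type oxygen on C2. Ionisation at C2 therefore gives a 2-oxonia-diene C2=O1+–C8a=C4a whose ends are the two atoms that the C3–C4 unit must bridge.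
- The C3–C4 unit is a vinyl ether; its oxygen becomes the C4 hydroxyl.
- Forward: ring A is bought intact, the C18 chain is attached through O1–C2, and ring B is closed in one event.
- Stereochemistry: the C2/C4 cis relation comes from the cycloaddition topology; the absolute sense comes from an (R)-1-phenylethyl group on the vinyl ether oxygen, which also makes the two cis adducts separable diastereomers and is removed by hydrogenolysis.

Key step: step 5

Assumption: the chiral vinyl ether is taken to react through its s-trans conformer with the carbinol C–H in the enol-ether plane, so that the face anti to phenyl is attacked and the (R) group leads to (2S,4R); if the opposite sense were found, (S)-1-phenylethanol would be used with no other change.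

Step 1
Reactants: 1 octadecanal
Product: 2 1-chloro-1-(ethylsulfanyl)octadecane (racemic)
Conditions: EtSH, HCl (g), CaCl2, CH2Cl2, −20 → 0 °C; used crude
Reagents that add atoms: ethanethiol (CCS); hydrogen chloride (Cl)
Why: Hemithioacetal formation and replacement of its hydroxyl by chloride through the sulfur-stabilised thionium ion is the classical aldehyde–thiol–HCl synthesis of α-chloroalkyl sulfides; the new stereocenter is racemic and is planarised in step 5.

Step 2
Reactants: 2 1-chloro-1-(ethylsulfanyl)octadecane; 3 cyclohexane-1,3-dione
Product: 5 3-{[1-(ethylsulfanyl)octadecyl]oxy}cyclohex-2-en-1-one (racemic), via sodium 3-oxocyclohex-1-en-1-olate 4 (not isolated)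
Conditions: NaH, DMF, 0 °C; then 2, 0 °C → rt
Reagents that add atoms: none
Why: The sodium enolate, a vinylogous carboxylate, should be alkylated at oxygen by the SN1-reactive α-chloro sulfide (O-alkylation of cyclic 1,3-dione enolates by α-heteroatom-stabilised chlorides, as known for chloromethyl ethers), which fixes the O1–C2 bond; no defined stereocenter is set.

Step 3
Reactants: 5 3-{[1-(ethylsulfanyl)octadecyl]oxy}cyclohex-2-en-1-one
Product: 6 3-[(1-chlorooctadecyl)oxy]cyclohex-2-en-1-one (racemic)
Conditions: SO2Cl2, CH2Cl2, −78 °C; then cyclohexene; concentrated cold and used at once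
Reagents that add atoms: sulfuryl chloride (O=S(=O)(Cl)Cl)
Why: Sulfur is chlorinated far faster than the push-pull alkene and the chlorosulfonium ion collapses with chloride to the α-chloro ether, the known chlorinolysis of O,S-acetals such as (methylsulfanyl)methyl esters; chlorine, unlike sulfur or oxygen, cannot later act as a donor that expels the dione.

Step 4
Reactants: 7 (1R)-1-phenylethan-1-ol; 8 ethyl vinyl ether
Product: 9 [(1R)-1-(ethenyloxy)ethyl]benzene
Conditions: Hg(OAc)2 (cat.), ethyl vinyl ether as solvent, reflux
Reagents that add atoms: none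
Why: Mercury acetate-catalysed transvinylation (alkoxymercuration–dealkoxymercuration) exchanges the ethoxy group for the chiral alkoxy group without touching the carbinol C–O bond, so the R configuration is retained.

Step 5
Reactants: 6 3-[(1-chlorooctadecyl)oxy]cyclohex-2-en-1-one; 9 [(1R)-1-(ethenyloxy)ethyl]benzene
Product: 11 (2S,4R)-2-heptadecyl-4-[(1R)-1-phenylethoxy]-2,3,4,6,7,8-hexahydro-5H-chromen-5-one, via octadecylidene(3-oxocyclohex-1-en-1-yl)oxonium triflate 10 (not isolated)
Conditions: AgOSO2CF3 (added last), 2,6-di-tert-butyl-4-methylpyridine, 4 Å molecular sieves, CH2Cl2, −78 → −40 °C; aq. NaHCO3; chromatography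
Reagents that add atoms: none
Why: Proposed new method: Ag+ removes chloride from 6 to give oxocarbenium ion 10, a cationic 2-oxadiene (C2=O1+–C8a=C4a) in which O1 is still bound to ring A; the CH2 terminus of 9 adds to C2, the resulting alkoxycarbenium ion at C4 is trapped by the nucleophilic α-carbon C4a of the vinylogous ester, and loss of the C4a proton to the pyridine base restores the C4a=C8a bond, so that C2–C3 and C4–C4a form in one polar, highly asynchronous inverse-electron-demand [4+2] event. The closest known reaction type is the oxa-Povarov reaction of aryl oxocarbenium ions with alkenes (2,4-cis chromans), together with the Prins-type closure of dioxinone (vinylogous ester) α-carbons onto oxocarbenium ions; new is the use of a vinylogous ester enol oxygen in place of the aryl ether. Ring B is the only ring closed: formally by [4+2] cycloaddition, in the stepwise limit by a favoured 6-(enolendo)-exo-trig attack of C4a on the exocyclic C4=O+ bond. The C2/C4 cis relation should follow from a chair-like (endo) transition state with the heptadecyl chain and the alkoxy group both pseudo-equatorial, and the absolute sense from the (R)-1-phenylethyl group, which in the s-trans conformer of 9 shields one face of the enol ether so that both bonds form anti to phenyl, giving 4R and hence 2S; the other cis adduct is a diastereomer, not an enantiomer, of 11 and is removed by chromatography. The step needs (a) ionisation at C2 without loss of the dione as a vinylogous carboxylate, secured by the chloride leaving group and the halophilic silver salt, (b) capture of the C4 cation by C4a and not by a second molecule of 9, secured by the six-membered intramolecular closure, low temperature and only a slight excess of 9, and (c) survival of the acid-labile allylic C4–O bond, secured by the hindered base.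

Step 6
Reactants: 11 (2S,4R)-2-heptadecyl-4-[(1R)-1-phenylethoxy]-2,3,4,6,7,8-hexahydro-5H-chromen-5-one
Product: 12 (2S,4R)-2-heptadecyl-4-hydroxy-2,3,4,6,7,8-hexahydro-5H-chromen-5-one (CNP0197950.1)
Conditions: H2 (1 atm), Pd/C, EtOAc, rt
Reagents that add atoms: none
Why: Hydrogenolysis cleaves only the benzylic C–O bond of the 1-phenylethyl ether, the tetrasubstituted push-pull C4a=C8a bond and the ring C4–O bond being expected to survive under neutral conditions, and neither stereocenter is touched.

**Compound list**
1 | octadecanal | CCCCCCCCCCCCCCCCCC=O | starting material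
2 | 1-chloro-1-(ethylsulfanyl)octadecane (racemic) | CCCCCCCCCCCCCCCCCC(Cl)SCC | intermediate
3 | cyclohexane-1,3-dione | O=C1CCCC(=O)C1 | starting material
4 | sodium 3-oxocyclohex-1-en-1-olate (formed in the flask, not isolated) | [Na+].[O-]C1=CC(=O)CCC1 | intermediate
5 | 3-{[1-(ethylsulfanyl)octadecyl]oxy}cyclohex-2-en-1-one (racemic) | CCCCCCCCCCCCCCCCCC(SCC)OC1=CC(=O)CCC1 | intermediate
6 | 3-[(1-chlorooctadecyl)oxy]cyclohex-2-en-1-one (racemic) | CCCCCCCCCCCCCCCCCC(Cl)OC1=CC(=O)CCC1 | intermediate
7 | (1R)-1-phenylethan-1-ol | C[C@@H](O)c1ccccc1 | starting material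
8 | ethyl vinyl ether (ethoxyethene) | CCOC=C | starting material
9 | [(1R)-1-(ethenyloxy)ethyl]benzene | C[C@@H](OC=C)c1ccccc1 | intermediate
10 | octadecylidene(3-oxocyclohex-1-en-1-yl)oxonium trifluoromethanesulfonate (formed in the flask, not isolated) | CCCCCCCCCCCCCCCCCC=[O+]C1=CC(=O)CCC1.[O-]S(=O)(=O)C(F)(F)F | intermediate
11 | (2S,4R)-2-heptadecyl-4-[(1R)-1-phenylethoxy]-2,3,4,6,7,8-hexahydro-5H-chromen-5-one | CCCCCCCCCCCCCCCCC[C@H]1C[C@@H](O[C@H](C)c3ccccc3)C2=C(CCCC2=O)O1 | intermediate
12 | (2S,4R)-2-heptadecyl-4-hydroxy-2,3,4,6,7,8-hexahydro-5H-chromen-5-one | CCCCCCCCCCCCCCCCC[C@H]1C[C@@H](O)C2=C(CCCC2=O)O1 | target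

**Step count:** 6 steps in total. Longest linear sequence: 5 steps (1, 2, 3, 5, 6); step 4 is a one-step branch.

**Steps most likely to fail**

Step 5 (key step, proposed new method).
- What may go wrong: oligomerisation of the vinyl ether outrunning ring closure; proton loss from cation 10 to an enol ether; incomplete facial or cis selectivity; fragmentation of the 1-phenylethyl group from the C4 alkoxycarbenium ion.
- Fallback, known reactions only, from 1 back to the route at 11:
 - Brown allylation of 1 with the B-allyldiisopinocampheylborane derived from (−)-α-pinene should give (4S)-henicos-1-en-4-ol F1.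
 - Acid-catalysed condensation of F1 with 3 (TsOH, benzene, water removal) should give 3-{[(4S)-henicos-1-en-4-yl]oxy}cyclohex-2-en-1-one F2.
 - Lemieux–Johnson cleavage of its terminal alkene (OsO4 cat., NaIO4, 2,6-lutidine) should give (3S)-3-[(3-oxocyclohex-1-en-1-yl)oxy]icosanal F3.
 - With trimethyl[(1R)-1-phenylethoxy]silane F4 (from 7, chlorotrimethylsilane, imidazole) and catalytic TMSOTf at −78 °C, the aldehyde should be converted into the C4 alkoxycarbenium ion and close ring B by the Prins-type addition of the vinylogous ester carbon known for dioxinones. C2 is then fixed by the allylation and C4 is set cis by the chair-like closure, giving 11.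

Step 2.
- What may go wrong: alkylation at the central carbon of the dione instead of oxygen; migration of the alkyl group from oxygen to carbon through a thionium–enolate ion pair; elimination of HCl from 2.
- Fallback, from 1 back to the route at 6, forming O1–C8a instead of O1–C2 so that no ambident alkylation is involved:
 - Vinylmagnesium bromide and 1 should give icos-1-en-3-ol F5.
 - Its sodium alkoxide and 3-chlorocyclohex-2-en-1-one (addition–elimination) should give 3-(icos-1-en-3-yloxy)cyclohex-2-en-1-one F6.
 - Lemieux–Johnson cleavage should give 2-[(3-oxocyclohex-1-en-1-yl)oxy]nonadecanal F7.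
 - Pinnick oxidation should give 2-[(3-oxocyclohex-1-en-1-yl)oxy]nonadecanoic acid F8.
 - Kochi chlorodecarboxylation (Pb(OAc)4, LiCl) should give 6.

Step 3.
- What may go wrong: electrophilic chlorination at the α-carbon of the vinylogous ester; Pummerer-type chlorination of the S-ethyl group; hydrolysis of the labile chloride on handling.
- Fallback, from 5 back to the route at 11, without any electrophilic chlorine:
 - Oxidation of 5 with mCPBA (NaHCO3, CH2Cl2, 0 °C) should give the storable sulfone 3-{[1-(ethanesulfonyl)octadecyl]oxy}cyclohex-2-en-1-one F9.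
 - Treated with 9 and SnCl4 (CH2Cl2, −78 °C, hindered pyridine), the sulfinate should leave as it does from 2-sulfonyl cyclic ethers, giving the same oxocarbenium cation as in 10 and hence 11.

Further compounds
F1 | step 5 | (4S)-henicos-1-en-4-ol | CCCCCCCCCCCCCCCCC[C@H](O)CC=C
F2 | step 5 | 3-{[(4S)-henicos-1-en-4-yl]oxy}cyclohex-2-en-1-one | CCCCCCCCCCCCCCCCC[C@H](OC1=CC(=O)CCC1)CC=C
F3 | step 5 | (3S)-3-[(3-oxocyclohex-1-en-1-yl)oxy]icosanal | CCCCCCCCCCCCCCCCC[C@H](OC1=CC(=O)CCC1)CC=O
F4 | step 5 | trimethyl[(1R)-1-phenylethoxy]silane | C[C@@H](O[Si](C)(C)C)c1ccccc1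
F5 | step 2 | icos-1-en-3-ol (racemic) | CCCCCCCCCCCCCCCCCC(O)C=C
F6 | step 2 | 3-(icos-1-en-3-yloxy)cyclohex-2-en-1-one (racemic) | CCCCCCCCCCCCCCCCCC(OC1=CC(=O)CCC1)C=C
F7 | step 2 | 2-[(3-oxocyclohex-1-en-1-yl)oxy]nonadecanal (racemic) | CCCCCCCCCCCCCCCCCC(OC1=CC(=O)CCC1)C=O
F8 | step 2 | 2-[(3-oxocyclohex-1-en-1-yl)oxy]nonadecanoic acid (racemic) | CCCCCCCCCCCCCCCCCC(OC1=CC(=O)CCC1)C(=O)O
F9 | step 3 | 3-{[1-(ethanesulfonyl)octadecyl]oxy}cyclohex-2-en-1-one (racemic) | CCCCCCCCCCCCCCCCCC(OC1=CC(=O)CCC1)S(=O)(=O)CC
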